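**Strategy.** Each drimane core is assembled from an acyclic 1,6-enyne in one cationic bicyclisation that exploits the quaternary C10 shared by rings A and B. Gold activation of the C8≡C12 alkyne lets the (E)-C9=C10 alkene close ring B; the tertiary C10 cation is then captured by C1 of a silyl enol ether hung on C4, closing ring A through the C1–C10 bond. This one operation builds the trans-fused decalin, the C9 and C10 stereocentres and the C8 exocyclic methylene, under control of the C4/C5 diad, which comes from conjugate addition–allylation on a cyclohexenone template that is later cleaved. (2R,3S)-Isocitrate is attached by reductive etherification; three monomers are then esterified in sequence.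

Key step: step 11

Remark on numbering: ring carbons C1–C10 are numbered as in drimanes; C11 is the CH2O on C9, C12 the exocyclic methylene carbon on C8, C15 the oxygenated CH2 on C4. "Drim-8(12)-ene core" means 5α-H, 9α-H (C11 β, equatorial), 10β-CH3, 4β-CH3 (axial) and 4α-CH2O (equatorial). Isocitrate atoms: C1' (ester carbon on the ether carbon), C2' (ether CH), C3' (CH), C4' (CH2), C5' (carboxyl on C4'), C6' (carboxyl on C3'). PMB = 4-methoxybenzyl, TBS = tert-butyldimethylsilyl, TIPS = triisopropylsilyl.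

Assumption: the sense of induction of the copper catalyst in step 3 is assigned by analogy; the ligand enantiomer that delivers the alkenyl group to the Si face of C3 of enone 5 is the one to use. Monopotassium (2R,3S)-isocitrate (24) is taken as a commercial chiral-pool material.

**Route**

Step 1
Reactants: 1 but-2-yn-1-ol
Product: 2 PMB ether of but-2-yn-1-ol
Conditions: NaH, PMBCl, Bu4NI (cat.), THF/DMF, 0 °C to rt
Reagents that add atoms: 4-methoxybenzyl chloride, COc1ccc(CCl)cc1
Why: Williamson ether synthesis on a primary propargylic alkoxide; no stereocentre is involved.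

Step 2
Reactants: 2 PMB ether of but-2-yn-1-ol
Product: 4 (E)-3-iodobut-2-enyl PMB ether, via alkenylzirconocene chloride 3 (not isolated)
Conditions: Cp2Zr(H)Cl, THF, rt to 40 °C; then I2, 0 °C
Reagents that add atoms: iodine, II
Why: syn-hydrozirconation puts zirconium on the less hindered, methyl-bearing alkyne carbon after equilibration, and iodinolysis with retention gives the (E)-vinyl iodide (iodine trans to CH2OPMB).

Step 3
Reactants: 4 (E)-3-iodobut-2-enyl PMB ether; 5 2-methylcyclohex-2-en-1-one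
Product: 9 (2R,3R)-2-allyl-2-methyl-3-[(E)-4-(PMB-oxy)but-2-en-2-yl]cyclohexan-1-one, via alkenyllithium 6 (not isolated), via alkenylmagnesium bromide 7 (not isolated), via magnesium enolate 8 (not isolated)
Conditions: t-BuLi (2 equiv), Et2O, −78 °C; MgBr2·OEt2; 5, Cu(OTf)2 (5 mol%), chiral hydroxyalkyl imidazolinium salt (carbene ligand precursor, 6 mol%), Et2O, −30 to 0 °C; then allyl iodide, DMPU, 0 °C to rt
Reagents that add atoms: allyl iodide, C=CCI
Why: copper-catalysed asymmetric conjugate addition of a Grignard reagent to an α-substituted enone with magnesium enolate trapping; the chiral copper complex sets C3 (future C5) and allyl iodide enters anti to the new alkenyl group, giving the trans quaternary C2 (future C4).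

Step 4
Reactants: 9 (2R,3R)-2-allyl-2-methyl-3-alkenylcyclohexanone
Product: 11 (2R,3R)-2-allyl-6-hydroxy-2-methyl-3-alkenylcyclohexanone (C6 epimers), via potassium enolate 10 (not isolated)
Conditions: KHMDS, THF, −78 °C; 2-(phenylsulfonyl)-3-phenyloxaziridine; NH4Cl
Reagents that add atoms: 2-(phenylsulfonyl)-3-phenyloxaziridine, O=S(=O)(c1ccccc1)N1OC1c1ccccc1
Why: enolate oxidation by an N-sulfonyloxaziridine; only C6 can enolise because C2 is quaternary, and the new carbinol centre is destroyed in step 6.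

Step 5
Reactants: 11 α-hydroxy ketone
Product: 12 (2R,3R)-6-hydroxy-2-methyl-2-(2-oxopropyl)-3-alkenylcyclohexanone
Conditions: PdCl2 (10 mol%), CuCl, O2 (1 atm), DMF/H2O 7:1, rt
Reagents that add atoms: water, O
Why: Wacker oxidation converts the terminal allyl group into a methyl ketone, while the trisubstituted alkene is too hindered to coordinate divalent palladium.

Step 6
Reactants: 12 hydroxy diketone
Product: 13 methyl (2R,3R)-2-methyl-6-oxo-2-(2-oxopropyl)-3-[(E)-4-(PMB-oxy)but-2-en-2-yl]hexanoate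
Conditions: Pb(OAc)4, MeOH/benzene 1:1, 0 °C
Reagents that add atoms: methanol, CO
Why: Criegee-type oxidative cleavage of the α-ketol in methanol opens the template ring between C15 and C8, giving the C15 methyl ester and the C8 aldehyde without touching C4 or C5.

Step 7
Reactants: 13 aldehyde keto ester
Product: 14 methyl (2R,3R)-2-methyl-2-(2-oxopropyl)-3-[(E)-4-(PMB-oxy)but-2-en-2-yl]hept-6-ynoate
Conditions: dimethyl (1-diazo-2-oxopropyl)phosphonate, K2CO3, MeOH, 0 °C to rt
Reagents that add atoms: dimethyl (1-diazo-2-oxopropyl)phosphonate, CC(=O)C(=[N+]=[N-])P(=O)(OC)OC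
Why: Ohira–Bestmann (Seyferth–Gilbert) homologation turns the aldehyde into the terminal alkyne C8≡C12; the aldehyde reacts much faster than the methyl ketone.

Step 8
Reactants: 14 alkyne keto ester
Product: 16 methyl (2R,3R)-2-methyl-3-alkenyl-2-{2-[(TIPS)oxy]prop-2-en-1-yl}hept-6-ynoate, via lithium enolate 15 (not isolated)
Conditions: LiHMDS, THF, −78 °C; TIPSOTf, −78 °C; Et3N quench
Reagents that add atoms: triisopropylsilyl triflate, CC(C)[Si](OS(=O)(=O)C(F)(F)F)(C(C)C)C(C)C
Why: kinetic enolisation of the methyl ketone on its methyl side (the other α-carbon is a neopentyl-type CH2), with a base too weak to metalate the alkyne, then O-silylation gives the terminal silyl enol ether.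

Step 9
Reactants: 16 TIPS enol ether ester
Product: 17 (2R,3R)-2-methyl-3-alkenyl-2-{2-[(TIPS)oxy]prop-2-en-1-yl}hept-6-yn-1-ol
Conditions: LiAlH4, Et2O, 0 °C; Rochelle salt
Reagents that add atoms: none
Why: hydride reduction of the ester to the C15 primary alcohol; the bulky silyl enol ether, the alkyne and the alkene are inert to hydride.

Step 10
Reactants: 17 primary alcohol
Product: 18 cyclisation precursor (C15 TBS ether, C11 PMB ether, TIPS enol ether, terminal alkyne)
Conditions: TBSCl, imidazole, DMF, rt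
Reagents that add atoms: tert-butyldimethylsilyl chloride, CC(C)(C)[Si](C)(C)Cl
Why: standard silylation of the neopentyl-type primary alcohol under basic conditions that leave the silyl enol ether intact.

Step 11
Reactants: 18 cyclisation precursor
Product: 19 15-(TBS-oxy)-11-(PMB-oxy)drim-8(12)-en-2-one
Conditions: [Au(NCMe){P(t-Bu)2(2-biphenylyl)}]SbF6 (5 mol%), MeOH (3 equiv), CH2Cl2, −20 °C to rt
Reagents that add atoms: none
Why: Monovalent gold activates the terminal alkyne and the (E)-trisubstituted alkene attacks C8 through C9 in a chair transition state (ring B, 6-exo-dig at the alkyne and 6-endo at the alkene), leaving a vinylgold at C12 and a tertiary cation at C10; the silyl enol ether then attacks this cation through C1 (ring A, 6-endo at the enol ether π bond), and methanol removes the silyl group and supplies the proton for protodeauration. The closest known reaction types are gold- or indium-catalysed alkyne-initiated cationic cyclisations of 1,6-enynes that give a methylenecyclohexane with capture of the tertiary cation by a tethered carbon nucleophile, and the Lewis-acid alkylation of silyl enol ethers by tertiary cations. C9 and C10 are set by anti addition across the (E)-alkene, which places C11 and the new C1–C10 bond equatorial on ring B and the C10 methyl axial. Their sense relative to C5 follows from the chair in which the bulky C4 substituent on C5 is equatorial, and this gives the trans ring fusion. The step needs six- over five-membered closure at the alkyne, secured by the C10 methyl group that makes C10 the only tertiary cation site. It also needs carbon capture of the cation faster than proton loss or capture by the hindered ether oxygens or methanol, secured by the high π-nucleophilicity and six-membered reach of the enol ether.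

Step 12
Reactants: 19 bicyclic C2 ketone
Product: 21 15-(TBS-oxy)-11-(PMB-oxy)drim-8(12)-ene, via N-silyl hydrazone 20 (not isolated)
Conditions: TBSNHNHTBS, Sc(OTf)3 (1 mol%), CH2Cl2, rt; then KOt-Bu, t-BuOH, DMSO, rt
Reagents that add atoms: none
Why: Wolff–Kishner reduction in its room-temperature N-silylhydrazone variant removes the unhindered C2 carbonyl under conditions that spare the silyl ether, the PMB ether and the exocyclic alkene.

Step 13
Reactants: 21 fully protected drimene diol
Product: 22 15-(TBS-oxy)drim-8(12)-en-11-ol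
Conditions: DDQ, CH2Cl2/pH 7 buffer 10:1, 0 °C
Reagents that add atoms: none
Why: oxidative cleavage of the electron-rich PMB ether frees the C11 alcohol; the TBS ether and the 1,1-disubstituted alkene do not react.

Step 14
Reactants: 22 C11 alcohol
Product: 23 15-(TBS-oxy)drim-8(12)-en-11-al
Conditions: Dess–Martin periodinane, NaHCO3, CH2Cl2, 0 °C
Reagents that add atoms: none
Why: buffered Dess–Martin oxidation gives the β,γ-unsaturated aldehyde without epimerising C9 (C11 is already equatorial) or moving the double bond.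

Step 15
Reactants: 24 monopotassium (2R,3S)-isocitrate
Product: 25 (2S)-2-[(4R)-2,2-dimethyl-5-oxo-1,3-dioxolan-4-yl]butanedioic acid
Conditions: 2,2-dimethoxypropane, TsOH·H2O (1.1 equiv), acetone, rt
Reagents that add atoms: 2,2-dimethoxypropane, COC(C)(C)OC
Why: acetonide (1,3-dioxolan-4-one) formation is selective for the α-hydroxy acid unit (five-membered ring) and is faster than lactonisation at room temperature; both stereocentres come unchanged from the chiral pool.

Step 16
Reactants: 25 dioxolanone diacid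
Product: 27 bis(trimethylsilyl) (2S)-2-[(1R)-2-methoxy-2-oxo-1-(trimethylsilyloxy)ethyl]butanedioate, via disodium carboxylate 26 (not isolated)
Conditions: NaOMe (2.1 equiv), MeOH, 0 °C; evaporate; TMSCl (3.3 equiv), pyridine, CH2Cl2, 0 °C to rt; filter, use crude
Reagents that add atoms: sodium methoxide, C[O-].[Na+]; chlorotrimethylsilane, C[Si](C)(C)Cl
Why: methoxide opens the activated dioxolanone acyl group to the C1' methyl ester while the two carboxylates are inert, and persilylation without acidification prevents lactonisation of the freed hydroxyl.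

Step 17
Reactants: 23 C11 aldehyde; 27 tris-silylated isocitrate C1' methyl ester
Product: 28 (2S)-2-[(1R)-1-{[15-(TBS-oxy)drim-8(12)-en-11-yl]oxy}-2-methoxy-2-oxoethyl]butanedioic acid
Conditions: Et3SiH (1.5 equiv), TMSOTf (0.2 equiv), CH2Cl2, −78 to −40 °C; then aq. citric acid, THF
Reagents that add atoms: none
Why: reductive etherification: the silyl ether adds to the Lewis-acid-activated aldehyde, the resulting oxocarbenium ion is reduced by the silane, and work-up cleaves the silyl esters; the C11–O bond forms without touching C2', C3' or C9.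

Step 18
Reactants: 28 ether diacid
Product: 29 methyl (2R)-2-{[15-(TBS-oxy)drim-8(12)-en-11-yl]oxy}-2-[(3S)-2,5-dioxooxolan-3-yl]acetate
Conditions: Ac2O, CH2Cl2, rt; toluene azeotrope
Reagents that add atoms: none
Why: dehydration of the 1,2-diacid gives the five-membered cyclic anhydride, which differentiates C5' and C6' for the next steps.

Step 19
Reactants: 29 cyclic anhydride
Product: 30 acid monomer (C5' allyl ester, C6' free acid, C1' methyl ester, C15 TBS ether)
Conditions: allyl alcohol (5 equiv), DMAP (0.1 equiv), CH2Cl2, 0 °C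
Reagents that add atoms: allyl alcohol, C=CCO
Why: nucleophile-catalysed alcoholysis of a 2-substituted succinic anhydride goes at the less hindered carbonyl (C5', next to CH2) and leaves the branched C6' carboxyl free.

Step 20
Reactants: 29 cyclic anhydride
Product: 31 C5' methyl ester C6' acid
Conditions: MeOH (10 equiv), DMAP (0.1 equiv), CH2Cl2, 0 °C
Reagents that add atoms: methanol, CO
Why: the same regioselective anhydride opening at the less hindered C5' carbonyl, here with methanol.

Step 21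
Reactants: 31 C6' acid
Product: 32 C6' allyl ester (C1' and C5' methyl esters, C15 TBS ether)
Conditions: allyl bromide, KHCO3, DMF, rt
Reagents that add atoms: allyl bromide, C=CCBr
Why: carboxylate O-alkylation under weakly basic conditions that do not trigger β-elimination of the C2' alkoxy group.

Step 22
Reactants: 32 TBS ether triester
Product: 33 alcohol monomer (C15–OH free; C6' allyl ester)
Conditions: HF·pyridine, THF/pyridine, 0 °C to rt
Reagents that add atoms: none
Why: fluoride-mediated cleavage of the primary silyl ether in buffered medium leaves the methyl and allyl esters and the exocyclic alkene intact.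

Step 23
Reactants: 33 alcohol monomer; 30 acid monomer
Product: 34 dimer silyl ether (ester between C15–O of unit A and C6' of unit B)
Conditions: EDC·HCl, DMAP (0.3 equiv), CH2Cl2, 0 °C to rt
Reagents that add atoms: none
Why: Steglich esterification joins the neopentyl-type C15 alcohol to the only free carboxyl of 30; low temperature and substoichiometric DMAP limit epimerisation at C3'.

Step 24
Reactants: 34 dimer silyl ether
Product: 35 dimer alcohol (C15–OH of unit B free)
Conditions: HF·pyridine, THF/pyridine, 0 °C to rt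
Reagents that add atoms: none
Why: selective desilylation as in step 22; all ester groups survive.

Step 25
Reactants: 35 dimer alcohol; 30 acid monomer
Product: 36 trimer silyl ether (three allyl esters, TBS on C15 of unit C)
Conditions: EDC·HCl, DMAP (0.3 equiv), CH2Cl2, 0 °C to rt
Reagents that add atoms: none
Why: second Steglich esterification, identical in type to step 23, adds unit C.

Step 26
Reactants: 36 trimer silyl ether
Product: 37 trimer alcohol tris(allyl ester)
Conditions: HF·pyridine, THF/pyridine, 0 °C to rt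
Reagents that add atoms: none
Why: desilylation frees the C15 hydroxyl of unit C without ester cleavage.

Step 27
Reactants: 37 trimer alcohol tris(allyl ester)
Product: 38 target
Conditions: Pd(PPh3)4 (10 mol%), morpholine (6 equiv), THF, 0 °C to rt
Reagents that add atoms: none
Why: Tsuji–Trost deallylation by zerovalent palladium with an amine allyl acceptor frees the three carboxylic acids under neutral conditions that spare the methyl esters, the inter-unit esters and the exocyclic alkenes.

**Compound list**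

1 | but-2-yn-1-ol | CC#CCO | starting material
2 | 1-[(but-2-yn-1-yloxy)methyl]-4-methoxybenzene | CC#CCOCc1ccc(OC)cc1 | intermediate
3 | chloridobis(cyclopentadienyl)[(2E)-4-(4-methoxybenzyloxy)but-2-en-2-yl]zirconium | Cl[Zr](C1C=CC=C1)(C1C=CC=C1)/C(C)=C/COCc1ccc(OC)cc1 | intermediate
4 | 1-({[(2E)-3-iodobut-2-en-1-yl]oxy}methyl)-4-methoxybenzene | I/C(C)=C/COCc1ccc(OC)cc1 | intermediate
5 | 2-methylcyclohex-2-en-1-one | CC1=CCCCC1=O | starting material
6 | [(2Z)-4-(4-methoxybenzyloxy)but-2-en-2-yl]lithium | [Li]/C(C)=C/COCc1ccc(OC)cc1 | intermediate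
7 | [(2E)-4-(4-methoxybenzyloxy)but-2-en-2-yl]magnesium bromide | Br[Mg]/C(C)=C/COCc1ccc(OC)cc1 | intermediate
8 | bromomagnesium (3R)-2-methyl-3-[(2E)-4-(PMB-oxy)but-2-en-2-yl]cyclohex-1-en-1-olate | Br[Mg]OC1=C(C)[C@@H](/C(C)=C/COCc2ccc(OC)cc2)CCC1 | intermediate
9 | (2R,3R)-2-allyl-2-methyl-3-[(2E)-4-(PMB-oxy)but-2-en-2-yl]cyclohexan-1-one | O=C1CCC[C@H](/C(C)=C/COCc2ccc(OC)cc2)[C@@]1(C)CC=C | intermediate
10 | potassium enolate of 9 (C1=C6) | [K]OC1=CCC[C@H](/C(C)=C/COCc2ccc(OC)cc2)[C@@]1(C)CC=C | intermediate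
11 | (2R,3R)-2-allyl-6-hydroxy-2-methyl-3-[(2E)-4-(PMB-oxy)but-2-en-2-yl]cyclohexan-1-one (C6 epimers) | O=C1C(O)CC[C@H](/C(C)=C/COCc2ccc(OC)cc2)[C@@]1(C)CC=C | intermediate
12 | (2R,3R)-6-hydroxy-2-methyl-2-(2-oxopropyl)-3-[(2E)-4-(PMB-oxy)but-2-en-2-yl]cyclohexan-1-one | O=C1C(O)CC[C@H](/C(C)=C/COCc2ccc(OC)cc2)[C@@]1(C)CC(C)=O | intermediate
13 | methyl (2R,3R)-2-methyl-6-oxo-2-(2-oxopropyl)-3-[(2E)-4-(PMB-oxy)but-2-en-2-yl]hexanoate | O=CCC[C@H](/C(C)=C/COCc1ccc(OC)cc1)[C@](C)(C(=O)OC)CC(C)=O | intermediate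
14 | methyl (2R,3R)-2-methyl-2-(2-oxopropyl)-3-[(2E)-4-(PMB-oxy)but-2-en-2-yl]hept-6-ynoate | C#CCC[C@H](/C(C)=C/COCc1ccc(OC)cc1)[C@](C)(C(=O)OC)CC(C)=O | intermediate
15 | lithium enolate of 14 (methyl side) | C#CCC[C@H](/C(C)=C/COCc1ccc(OC)cc1)[C@](C)(C(=O)OC)CC(=C)O[Li] | intermediate
16 | methyl (2R,3R)-2-methyl-3-[(2E)-4-(PMB-oxy)but-2-en-2-yl]-2-{2-[(triisopropylsilyl)oxy]prop-2-en-1-yl}hept-6-ynoate | C#CCC[C@H](/C(C)=C/COCc1ccc(OC)cc1)[C@](C)(C(=O)OC)CC(=C)O[Si](C(C)C)(C(C)C)C(C)C | intermediate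
17 | (2R,3R)-2-methyl-3-[(2E)-4-(PMB-oxy)but-2-en-2-yl]-2-{2-[(triisopropylsilyl)oxy]prop-2-en-1-yl}hept-6-yn-1-ol | C#CCC[C@H](/C(C)=C/COCc1ccc(OC)cc1)[C@](C)(CO)CC(=C)O[Si](C(C)C)(C(C)C)C(C)C | intermediate
18 | TBS ether of 17 (cyclisation precursor) | C#CCC[C@H](/C(C)=C/COCc1ccc(OC)cc1)[C@](C)(CO[Si](C)(C)C(C)(C)C)CC(=C)O[Si](C(C)C)(C(C)C)C(C)C | intermediate
19 | 15-(TBS-oxy)-11-(PMB-oxy)drim-8(12)-en-2-one | C=C1CC[C@H]2[C@](C)(CO[Si](C)(C)C(C)(C)C)CC(=O)C[C@]2(C)[C@H]1COCc1ccc(OC)cc1 | intermediate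
20 | N-TBS hydrazone of 19 | C=C1CC[C@H]2[C@](C)(CO[Si](C)(C)C(C)(C)C)CC(=NN[Si](C)(C)C(C)(C)C)C[C@]2(C)[C@H]1COCc1ccc(OC)cc1 | intermediate
21 | 15-(TBS-oxy)-11-(PMB-oxy)drim-8(12)-ene | C=C1CC[C@H]2[C@](C)(CO[Si](C)(C)C(C)(C)C)CCC[C@]2(C)[C@H]1COCc1ccc(OC)cc1 | intermediate
22 | 15-(TBS-oxy)drim-8(12)-en-11-ol | C=C1CC[C@H]2[C@](C)(CO[Si](C)(C)C(C)(C)C)CCC[C@]2(C)[C@H]1CO | intermediate
23 | 15-(TBS-oxy)drim-8(12)-en-11-al | C=C1CC[C@H]2[C@](C)(CO[Si](C)(C)C(C)(C)C)CCC[C@]2(C)[C@H]1C=O | intermediate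
24 | monopotassium (2R,3S)-isocitrate | O[C@@H](C(=O)[O-])[C@H](CC(=O)O)C(=O)O.[K+] | starting material
25 | (2S)-2-[(4R)-2,2-dimethyl-5-oxo-1,3-dioxolan-4-yl]butanedioic acid | CC1(C)O[C@H]([C@H](CC(=O)O)C(=O)O)C(=O)O1 | intermediate
26 | disodium (2S)-2-[(1R)-1-hydroxy-2-methoxy-2-oxoethyl]butanedioate | O[C@@H](C(=O)OC)[C@H](CC(=O)[O-])C(=O)[O-].[Na+].[Na+] | intermediate
27 | bis(trimethylsilyl) (2S)-2-[(1R)-2-methoxy-2-oxo-1-(trimethylsilyloxy)ethyl]butanedioate | C[Si](C)(C)O[C@@H](C(=O)OC)[C@H](CC(=O)O[Si](C)(C)C)C(=O)O[Si](C)(C)C | intermediate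
28 | (2S)-2-[(1R)-1-{[15-(TBS-oxy)drim-8(12)-en-11-yl]oxy}-2-methoxy-2-oxoethyl]butanedioic acid | C=C1CC[C@H]2[C@](C)(CO[Si](C)(C)C(C)(C)C)CCC[C@]2(C)[C@H]1CO[C@@H](C(=O)OC)[C@H](CC(=O)O)C(=O)O | intermediate
29 | methyl (2R)-2-{[15-(TBS-oxy)drim-8(12)-en-11-yl]oxy}-2-[(3S)-2,5-dioxooxolan-3-yl]acetate | C=C1CC[C@H]2[C@](C)(CO[Si](C)(C)C(C)(C)C)CCC[C@]2(C)[C@H]1CO[C@@H](C(=O)OC)[C@@H]1CC(=O)OC1=O | intermediate
30 | acid monomer: (2S)-2-[(1R)-1-{[15-(TBS-oxy)drim-8(12)-en-11-yl]oxy}-2-methoxy-2-oxoethyl]-4-oxo-4-(prop-2-en-1-yloxy)butanoic acid | C=C1CC[C@H]2[C@](C)(CO[Si](C)(C)C(C)(C)C)CCC[C@]2(C)[C@H]1CO[C@@H](C(=O)OC)[C@H](CC(=O)OCC=C)C(=O)O | intermediate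
31 | (2S)-2-[(1R)-1-{[15-(TBS-oxy)drim-8(12)-en-11-yl]oxy}-2-methoxy-2-oxoethyl]-4-methoxy-4-oxobutanoic acid | C=C1CC[C@H]2[C@](C)(CO[Si](C)(C)C(C)(C)C)CCC[C@]2(C)[C@H]1CO[C@@H](C(=O)OC)[C@H](CC(=O)OC)C(=O)O | intermediate
32 | C6' allyl ester of 31 | C=C1CC[C@H]2[C@](C)(CO[Si](C)(C)C(C)(C)C)CCC[C@]2(C)[C@H]1CO[C@@H](C(=O)OC)[C@H](CC(=O)OC)C(=O)OCC=C | intermediate
33 | alcohol monomer (15-hydroxy; C1', C5' methyl esters; C6' allyl ester) | C=C1CC[C@H]2[C@](C)(CO)CCC[C@]2(C)[C@H]1CO[C@@H](C(=O)OC)[C@H](CC(=O)OC)C(=O)OCC=C | intermediate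
34 | dimer silyl ether | C=C1CC[C@H]2[C@](C)(COC(=O)[C@@H](CC(=O)OCC=C)[C@@H](OC[C@H]3C(=C)CC[C@H]4[C@](C)(CO[Si](C)(C)C(C)(C)C)CCC[C@]34C)C(=O)OC)CCC[C@]2(C)[C@H]1CO[C@@H](C(=O)OC)[C@H](CC(=O)OC)C(=O)OCC=C | intermediate
35 | dimer alcohol | C=C1CC[C@H]2[C@](C)(COC(=O)[C@@H](CC(=O)OCC=C)[C@@H](OC[C@H]3C(=C)CC[C@H]4[C@](C)(CO)CCC[C@]34C)C(=O)OC)CCC[C@]2(C)[C@H]1CO[C@@H](C(=O)OC)[C@H](CC(=O)OC)C(=O)OCC=C | intermediate
36 | trimer silyl ether | C=C1CC[C@H]2[C@](C)(COC(=O)[C@@H](CC(=O)OCC=C)[C@@H](OC[C@H]3C(=C)CC[C@H]4[C@](C)(COC(=O)[C@@H](CC(=O)OCC=C)[C@@H](OC[C@H]5C(=C)CC[C@H]6[C@](C)(CO[Si](C)(C)C(C)(C)C)CCC[C@]56C)C(=O)OC)CCC[C@]34C)C(=O)OC)CCC[C@]2(C)[C@H]1CO[C@@H](C(=O)OC)[C@H](CC(=O)OC)C(=O)OCC=C | intermediate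
37 | trimer alcohol tris(allyl ester) | C=C1CC[C@H]2[C@](C)(COC(=O)[C@@H](CC(=O)OCC=C)[C@@H](OC[C@H]3C(=C)CC[C@H]4[C@](C)(COC(=O)[C@@H](CC(=O)OCC=C)[C@@H](OC[C@H]5C(=C)CC[C@H]6[C@](C)(CO)CCC[C@]56C)C(=O)OC)CCC[C@]34C)C(=O)OC)CCC[C@]2(C)[C@H]1CO[C@@H](C(=O)OC)[C@H](CC(=O)OC)C(=O)OCC=C | intermediate
38 | target | C=C1CC[C@H]2[C@](C)(COC(=O)[C@@H](CC(=O)O)[C@@H](OC[C@H]3C(=C)CC[C@H]4[C@](C)(COC(=O)[C@@H](CC(=O)O)[C@@H](OC[C@H]5C(=C)CC[C@H]6[C@](C)(CO)CCC[C@]56C)C(=O)OC)CCC[C@]34C)C(=O)OC)CCC[C@]2(C)[C@H]1CO[C@@H](C(=O)OC)[C@H](CC(=O)OC)C(=O)O | target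

**Summary**

Total step count: 27. Longest linear sequence: 24 steps (steps 1–14, 17, 18, 20–27).

Steps most likely to fail:

1. Step 11 (key bicyclisation). The C10 cation may lose a proton or be captured by methanol before ring A closes, or be captured on the axial face to give the cis-fused isomer. Fallback: the two ring closures are separated, so that the cation is regenerated under conditions where only the enol ether can react. Starting from 18, buffered fluoride (TBAF, AcOH, THF, −78 °C) cleaves only the silyl enol ether to give methyl ketone F1. Gold-catalysed methoxycyclisation of the 1,6-enyne (Ph3PAuNTf2, MeOH, rt) closes ring B alone and stores the C10 cation as the tertiary methyl ether F2. Kinetic enol silylation as in step 8 gives the TIPS enol ether F3. Lewis-acid ionisation of the tertiary ether (TMSOTf cat., 2,6-di-tert-butylpyridine, CH2Cl2, −78 °C) then alkylates the silyl enol ether intramolecularly and forms the C1–C10 bond. The route is rejoined at 19.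

2. Step 17 (reductive etherification). Acetal formation between the hindered aldehyde and the poorly nucleophilic α-silyloxy ester may be slower than direct reduction of the aldehyde, and the acid may shift the exocyclic double bond. Fallback: the ether is made by O-alkylation instead. Dioxolanone 25 is converted into its diallyl ester F4 (allyl bromide, KHCO3, DMF) and methanolysed (MeOH, camphorsulfonic acid cat., rt) to the hydroxy triester F5. Alcohol 22 is converted into its triflate F6 (Tf2O, 2,6-lutidine, CH2Cl2, −78 °C), and F6 alkylates F5 (2,6-di-tert-butyl-4-methylpyridine, CH2Cl2, rt) to give the ether triester F7. Deallylation (Pd(PPh3)4, morpholine) returns to the route at 28.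

3. Step 3 (asymmetric conjugate addition–allylation). Facial selectivity may be poor and 1,2-addition may compete when a branched alkenyl Grignard reagent meets an α-substituted enone. Fallback: the enantioselective event is moved to the unsubstituted enone. Starting from 2, alkenylzirconocene 3 is added to cyclohex-2-en-1-one under rhodium/(S)-BINAP catalysis ([Rh(cod)(MeCN)2]BF4), and the enolate is silylated to the silyl enol ether F8. MeLi then MeI gives the trans-2-methyl ketone F9. Equilibrating silylation (TMSCl, NaI, Et3N, MeCN) gives the tetrasubstituted silyl enol ether F10. MeLi then allyl iodide alkylates anti to the alkenyl group and returns to the route at 9.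

Further compounds
F1 | step 11 | (3R,4R)-3-[(TBS-oxy)methyl]-3-methyl-4-[(2E)-4-(PMB-oxy)but-2-en-2-yl]oct-7-yn-2-one-type methyl ketone (18 without the TIPS group) | C#CCC[C@H](/C(C)=C/COCc1ccc(OC)cc1)[C@](C)(CO[Si](C)(C)C(C)(C)C)CC(C)=O
F2 | step 11 | monocyclic tertiary methyl ether (ring B closed, C10–OMe, C8 exocyclic methylene, methyl ketone side chain) | C=C1CC[C@@H]([C@](C)(CO[Si](C)(C)C(C)(C)C)CC(C)=O)[C@](C)(OC)[C@H]1COCc1ccc(OC)cc1
F3 | step 11 | TIPS enol ether of F2 | C=C1CC[C@@H]([C@](C)(CO[Si](C)(C)C(C)(C)C)CC(=C)O[Si](C(C)C)(C(C)C)C(C)C)[C@](C)(OC)[C@H]1COCc1ccc(OC)cc1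
F4 | step 17 | diallyl (2S)-2-[(4R)-2,2-dimethyl-5-oxo-1,3-dioxolan-4-yl]butanedioate | CC1(C)O[C@H]([C@H](CC(=O)OCC=C)C(=O)OCC=C)C(=O)O1
F5 | step 17 | diallyl (2S)-2-[(1R)-1-hydroxy-2-methoxy-2-oxoethyl]butanedioate | O[C@@H](C(=O)OC)[C@H](CC(=O)OCC=C)C(=O)OCC=C
F6 | step 17 | 15-(TBS-oxy)drim-8(12)-en-11-yl trifluoromethanesulfonate | C=C1CC[C@H]2[C@](C)(CO[Si](C)(C)C(C)(C)C)CCC[C@]2(C)[C@H]1COS(=O)(=O)C(F)(F)F
F7 | step 17 | diallyl (2S)-2-[(1R)-1-{[15-(TBS-oxy)drim-8(12)-en-11-yl]oxy}-2-methoxy-2-oxoethyl]butanedioate | C=C1CC[C@H]2[C@](C)(CO[Si](C)(C)C(C)(C)C)CCC[C@]2(C)[C@H]1CO[C@@H](C(=O)OC)[C@H](CC(=O)OCC=C)C(=O)OCC=C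
F8 | step 3 | trimethylsilyl enol ether of 3-[(2E)-4-(PMB-oxy)but-2-en-2-yl]cyclohexanone (C1=C2) | C[Si](C)(C)OC1=C[C@@H](/C(C)=C/COCc2ccc(OC)cc2)CCC1
F9 | step 3 | trans-2-methyl-3-[(2E)-4-(PMB-oxy)but-2-en-2-yl]cyclohexan-1-one | O=C1CCC[C@H](/C(C)=C/COCc2ccc(OC)cc2)[C@H]1C
F10 | step 3 | trimethylsilyl enol ether of F9 (tetrasubstituted, C1=C2) | C[Si](C)(C)OC1=C(C)[C@@H](/C(C)=C/COCc2ccc(OC)cc2)CCC1
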